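**Plan**
Retrosynthesis: cut the acetate O–C(=O) bond, then the C15'–O bond (back to a plain hexadecyl chain), then the anhydride C–O–C link (back to a maleate diester), and last the two C–C bonds on the alkene, ring C3–C1' and ring C4–CH3.
Forward: a hexadecylcopper reagent adds across dimethyl acetylenedicarboxylate (chain joined), iodomethane traps the vinylcopper (methyl joined), and saponification then acid closes the only ring, the furan-2,5-dione.
Enabling feature: C15' is the ω-1 methylene of the C1'–C16' chain, and the furan-2,5-dione ring opens in buffer to a cis-dicarboxylate head, so the molecule looks like a 2-branched stearate to a fatty acid hydroxylase.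
Stereochemistry: the single stereocentre, C15' (S), is set by the enzyme pocket in the C–H hydroxylation and is carried unchanged through O-acetylation.

Key step: step 4

Assumption: the chain is numbered C1' (on ring carbon C3) to C16' (terminal methyl) and the ring as furan-2,5-dione; the hydroxylase of step 4 is fixed at the family level (CYP102A1), and the variant with (S)-ω-1 selectivity is taken to come from a screen of active-site mutants.

**Step 1**
Reactants: 1 1-bromohexadecane
Product: 2 hexadecylmagnesium bromide (titrated stock solution in THF)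
Conditions: Mg turnings (1.2 equiv), I2 (crystal), THF, 25 → 60 °C
Reagents that add atoms: magnesium, [Mg]
Why: Insertion of magnesium metal into the primary C–Br bond (Grignard reagent formation) is routine for long-chain alkyl bromides, and slow addition of 1 to excess metal keeps Wurtz homocoupling low.

**Step 2**
Reactants: 2 hexadecylmagnesium bromide; 3 dimethyl acetylenedicarboxylate; 4 iodomethane
Product: 7 dimethyl (Z)-2-hexadecyl-3-methylbut-2-enedioate, via hexadecylcopper 5 (not isolated), via vinylcopper adduct 6 (not isolated)
Conditions: CuBr·SMe2 (1.0 equiv), THF, −40 °C; 3 (0.9 equiv), −78 °C; then HMPA, 4 (excess), −78 °C → rt; aq. NH4Cl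
Reagents that add atoms: none
Why: Transmetalation gives the alkylcopper 5, syn carbocupration of the electron-poor alkyne (conjugate addition of an organocopper reagent to an ynoate) places copper cis to the hexadecyl group in 6, and HMPA-promoted alkylation of the vinylcopper by iodomethane proceeds with retention, so the two ester groups end up cis as the later ring closure requires.

**Step 3**
Reactants: 7 dimethyl (Z)-2-hexadecyl-3-methylbut-2-enedioate
Product: 10 3-hexadecyl-4-methylfuran-2,5-dione (2-hexadecyl-3-methylmaleic anhydride), via dilithium dicarboxylate 8 (not isolated), via free cis-diacid 9 (not isolated)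
Conditions: LiOH·H2O (6 equiv), THF–MeOH–H2O, 40 °C; then 2 M HCl to pH 1, EtOAc; concentrate from PhMe
Reagents that add atoms: lithium hydroxide, [Li+].[OH-]
Why: Hydroxide saponifies both methyl esters (acyl-oxygen ester hydrolysis) to the dianion 8, and on acidification the cis-diacid 9 loses water spontaneously in a 5-exo-trig acyl substitution, as dialkylmaleic acids normally do, to give the anhydride 10.

**Step 4**
Reactants: 10 3-hexadecyl-4-methylfuran-2,5-dione
Product: 14 3-[(15S)-15-hydroxyhexadecyl]-4-methylfuran-2,5-dione, via opened dipotassium salt 11 (not isolated), via hydroxylated dipotassium salt 12 (not isolated), via hydroxy cis-diacid 13 (not isolated)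
Conditions: KOH (2.05 equiv), H2O–DMSO; then CYP102A1 (P450 BM3) variant from an active-site mutant panel (E. coli cell-free lysate), NADP+ (cat.), glucose dehydrogenase, D-glucose, catalase, air, K2HPO4/KH2PO4 buffer pH 8.0, 25 °C; then 2 M HCl to pH 1, EtOAc, concentrate below 30 °C
Reagents that add atoms: dioxygen, O=O
Why: Proposed new method: in the buffer the anhydride ring of 10 is open, so the enzyme meets the dianion 11, a 2-branched stearate mimic (eighteen carbon atoms from the C2 carboxylate carbon to C16') whose dicarboxylate head should dock at the cationic mouth of the substrate channel (Arg47/Tyr51) and send the chain end to the heme; after the usual reductive activation of O2, the ferryl-oxo porphyrin radical cation abstracts the pro-S hydrogen of C15' and hydroxyl rebound on the same face forms the C15'–O bond with retention, giving 12. The closest known reaction type is the sub-terminal (ω-1 to ω-3) hydroxylation of C12–C18 fatty acids by CYP102A1 and related self-sufficient P450 hydroxylases, which has not been shown for a 2,3-disubstituted maleate head group. No new ring is built; the furan-2,5-dione ring recloses on acidification, when one carboxyl group of the cis-diacid 13 attacks the other in a 5-exo-trig acyl substitution with loss of water. The C15' stereocentre is controlled only by the active-site pocket, which decides which enantiotopic C15'–H bond faces the oxidant, and the variant is picked in the screen for the (S) sense. The step needs ω-1 over ω, ω-2 and ω-3 attack and no oxidation of the allylic C1' methylene, the ring methyl group or the C3=C4 bond; the substrate secures the second point because those sites sit at the carboxylate anchor, far from the iron, and favours ω-1 over ω through the weaker secondary C–H bond, while the choice among the sub-terminal methylenes rests on the pocket that stows the C16' methyl group and is tuned by mutation at positions 78, 82, 87 and 328.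

**Step 5**
Reactants: 14 3-[(15S)-15-hydroxyhexadecyl]-4-methylfuran-2,5-dione
Product: 15 (2S)-16-(4-methyl-2,5-dioxo-2,5-dihydrofuran-3-yl)hexadecan-2-yl acetate (target)
Conditions: Ac2O (3 equiv), pyridine, DMAP (cat.), CH2Cl2, 0 °C → rt
Reagents that add atoms: acetic anhydride, CC(=O)OC(C)=O
Why: DMAP-catalysed O-acylation of the secondary alcohol (nucleophilic acyl substitution on acetic anhydride) leaves the C15'–O bond untouched, so the (S) configuration is retained, and the dehydrating medium keeps the anhydride ring closed.

**Compound list**
1 | 1-bromohexadecane | CCCCCCCCCCCCCCCCBr | starting material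
2 | hexadecylmagnesium bromide | CCCCCCCCCCCCCCCC[Mg]Br | intermediate
3 | dimethyl acetylenedicarboxylate (dimethyl but-2-ynedioate) | COC(=O)C#CC(=O)OC | starting material
4 | iodomethane | CI | starting material
5 | hexadecylcopper (as its MgBr2·SMe2 complex) | CCCCCCCCCCCCCCCC[Cu] | intermediate
6 | dimethyl 2-cuprio-3-hexadecylbut-2-enedioate, copper cis to the hexadecyl group, ester groups cis | COC(=O)/C([Cu])=C(/CCCCCCCCCCCCCCCC)C(=O)OC | intermediate
7 | dimethyl (Z)-2-hexadecyl-3-methylbut-2-enedioate | COC(=O)/C(C)=C(/CCCCCCCCCCCCCCCC)C(=O)OC | intermediate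
8 | dilithium (Z)-2-hexadecyl-3-methylbut-2-enedioate | [Li+].[Li+].[O-]C(=O)/C(C)=C(/CCCCCCCCCCCCCCCC)C(=O)[O-] | intermediate
9 | (Z)-2-hexadecyl-3-methylbut-2-enedioic acid | OC(=O)/C(C)=C(/CCCCCCCCCCCCCCCC)C(=O)O | intermediate
10 | 3-hexadecyl-4-methylfuran-2,5-dione | CCCCCCCCCCCCCCCCC1=C(C)C(=O)OC1=O | intermediate
11 | dipotassium (Z)-2-hexadecyl-3-methylbut-2-enedioate | [K+].[K+].[O-]C(=O)/C(C)=C(/CCCCCCCCCCCCCCCC)C(=O)[O-] | intermediate
12 | dipotassium (Z)-2-[(15S)-15-hydroxyhexadecyl]-3-methylbut-2-enedioate | [K+].[K+].[O-]C(=O)/C(C)=C(/CCCCCCCCCCCCCC[C@H](C)O)C(=O)[O-] | intermediate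
13 | (Z)-2-[(15S)-15-hydroxyhexadecyl]-3-methylbut-2-enedioic acid | OC(=O)/C(C)=C(/CCCCCCCCCCCCCC[C@H](C)O)C(=O)O | intermediate
14 | 3-[(15S)-15-hydroxyhexadecyl]-4-methylfuran-2,5-dione | C[C@H](O)CCCCCCCCCCCCCCC1=C(C)C(=O)OC1=O | intermediate
15 | (2S)-16-(4-methyl-2,5-dioxo-2,5-dihydrofuran-3-yl)hexadecan-2-yl acetate | CC(=O)O[C@@H](C)CCCCCCCCCCCCCCC1=C(C)C(=O)OC1=O | target

**Totals**
Total step count: 5. Longest linear sequence: 5 steps (1 → 2 → 7 → 10 → 14 → 15).

**Steps most likely to fail**

Step 4. The oxidant may attack the wrong chain carbon (ω, ω-2 or ω-3) or the wrong enantiotopic hydrogen, the dianionic head may bind too weakly for useful turnover, or the new carbinol may be oxidised on to the ketone. The fallback takes the C15' carbinol from the chiral pool and completes the chain by olefin cross-metathesis; it sets out from 3 and comes back at 12.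
- 11-Bromoundec-1-ene and magnesium in THF give undec-10-en-1-ylmagnesium bromide F1, which CuBr·SMe2 converts into undec-10-en-1-ylcopper F2.
- Syn addition of F2 to 3 gives dimethyl 2-cuprio-3-(undec-10-en-1-yl)but-2-enedioate F3 (copper cis to the chain), and methylation with 4 in HMPA gives dimethyl (Z)-2-methyl-3-(undec-10-en-1-yl)but-2-enedioate F4.
- Separately, (S)-2-methyloxirane is opened at its CH2 terminus by but-3-enylmagnesium bromide with CuI (cat.) in THF at −30 °C to give (2S)-hept-6-en-2-ol F5, the stereocentre being untouched.
- Cross-metathesis of F4 with excess F5 (second-generation Grubbs catalyst, RuCl2(=CHPh)(H2IMes)(PCy3), CH2Cl2, 40 °C) should give dimethyl (Z)-2-[(15S)-15-hydroxyhexadec-10-en-1-yl]-3-methylbut-2-enedioate F6 as an E/Z mixture at C10'=C11'; the tetrasubstituted maleate alkene is inert to the ruthenium carbene.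
- Hydrogenation with RhCl(PPh3)3 (H2, 1 atm, PhMe–EtOH) should saturate only that disubstituted alkene and give dimethyl (Z)-2-[(15S)-15-hydroxyhexadecyl]-3-methylbut-2-enedioate F7.
- Saponification with KOH in aqueous MeOH gives 12, and acidification as in step 4 leads through 13 to 14.

Step 2. Protonation or cis–trans isomerisation of the vinylcopper species may outrun its slow methylation, so that the methyl group is not delivered or the ester groups end up trans. The fallback brings the ring methyl in as a masked exocyclic methylene instead of as an electrophile; it sets out from 2 and comes back at 10.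
- Wohl–Ziegler bromination (NBS, AIBN, PhCF3, reflux) of commercial dimethyl mesaconate gives dimethyl 2-(bromomethyl)fumarate F8.
- Reagent 2 attacks F8 in an SN2' sense (Et2O–HMPA, 0 °C → rt) to give racemic dimethyl 2-hexadecyl-3-methylidenebutanedioate F9.
- Acid hydrolysis (aq. HCl–AcOH, reflux) gives 2-hexadecyl-3-methylidenebutanedioic acid F10.
- Heating in Ac2O closes the ring and moves the double bond into conjugation with both carbonyl groups, giving 10.

Step 3. Hydrolysis may stall at the hindered half-ester, or base may move the double bond out of the maleate position so that ring closure is no longer clean. The fallback makes the esters acid-labile and avoids base altogether; it sets out from 5 and comes back at 9.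
- Reagent 5 is added to commercial di-tert-butyl but-2-ynedioate at −78 °C to give di-tert-butyl 2-cuprio-3-hexadecylbut-2-enedioate F11 (copper cis to the chain).
- Methylation with 4 in HMPA gives di-tert-butyl (Z)-2-hexadecyl-3-methylbut-2-enedioate F12.
- CF3CO2H in CH2Cl2 at rt removes both tert-butyl groups as 2-methylpropene to give 9, which closes to 10 as in step 3.

**Further compounds**
F1 | step 4 | undec-10-en-1-ylmagnesium bromide | C=CCCCCCCCCC[Mg]Br
F2 | step 4 | undec-10-en-1-ylcopper | C=CCCCCCCCCC[Cu]
F3 | step 4 | dimethyl 2-cuprio-3-(undec-10-en-1-yl)but-2-enedioate, copper cis to the chain | COC(=O)/C([Cu])=C(/CCCCCCCCCC=C)C(=O)OC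
F4 | step 4 | dimethyl (Z)-2-methyl-3-(undec-10-en-1-yl)but-2-enedioate | COC(=O)/C(C)=C(/CCCCCCCCCC=C)C(=O)OC
F5 | step 4 | (2S)-hept-6-en-2-ol | C[C@H](O)CCCC=C
F6 | step 4 | dimethyl (Z)-2-[(15S)-15-hydroxyhexadec-10-en-1-yl]-3-methylbut-2-enedioate (E/Z mixture at C10'=C11') | COC(=O)/C(C)=C(/CCCCCCCCCC=CCCC[C@H](C)O)C(=O)OC
F7 | step 4 | dimethyl (Z)-2-[(15S)-15-hydroxyhexadecyl]-3-methylbut-2-enedioate | COC(=O)/C(C)=C(/CCCCCCCCCCCCCC[C@H](C)O)C(=O)OC
F8 | step 2 | dimethyl 2-(bromomethyl)fumarate (ester groups trans) | COC(=O)/C=C(\CBr)C(=O)OC
F9 | step 2 | dimethyl 2-hexadecyl-3-methylidenebutanedioate (racemic) | C=C(C(=O)OC)C(CCCCCCCCCCCCCCCC)C(=O)OC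
F10 | step 2 | 2-hexadecyl-3-methylidenebutanedioic acid (racemic) | C=C(C(=O)O)C(CCCCCCCCCCCCCCCC)C(=O)O
F11 | step 3 | di-tert-butyl 2-cuprio-3-hexadecylbut-2-enedioate, copper cis to the chain | CC(C)(C)OC(=O)/C([Cu])=C(/CCCCCCCCCCCCCCCC)C(=O)OC(C)(C)C
F12 | step 3 | di-tert-butyl (Z)-2-hexadecyl-3-methylbut-2-enedioate | CC(C)(C)OC(=O)/C(C)=C(/CCCCCCCCCCCCCCCC)C(=O)OC(C)(C)C
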